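# Proposed synthesis of irisoquin D by photochemical benzannulation of a diazo enone with a siloxyalkyne

## The problem

Irisoquin D (15) is 2-hydroxy-3-icosyl-5-methoxy-1,4-benzoquinone: one six-membered carbocycle, an unbranched C20 chain and no stereocentre, so the synthesis has to control position, not configuration. The ring is numbered C1 (carbonyl), C2 (OH), C3 (icosyl), C4 (carbonyl), C5 (OMe) and C6 (H). Four of the six ring carbons carry oxygen in three different states, and the methyl ether must sit at C5 and the free hydroxyl at C2, not the reverse and not the 6-methoxy arrangement; these isomers would be hard to separate in a waxy C20 series. The hydroxyquinone is a vinylogous acid and the methoxyquinone a vinylogous ester, so the two groups exchange, hydrolyse or re-esterify under base, nucleophiles or acidic methanol. The oxygens therefore have to be told apart before the quinone exists, and the quinone should appear late and meet only mild, buffered reagents. The long chain makes every intermediate lipophilic, which favours ethereal, chlorinated or hydrocarbon solvents and argues against alkylating a preformed, fully oxygenated arene with a C20 halide. The enabling feature is C3: an alkyl-bearing carbon flanked by two oxygenated carbons (C2 and C4) is what an alkyl ynol ether gives when its alkyl-bearing carbon bonds to the carbonyl carbon of a ketene. The other four carbons (C4, C5, C6, C1) then form a vinylketene with the methoxy group at its terminus, and in the resulting phenol C1 is the only position para to the C4 hydroxyl, so the fourth oxygen can enter at one place only.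

## Retrosynthesis

**15 to 14.** The last disconnection cuts only the O–Si bond at the C2 oxygen, leading back to silyl quinone 14. Carrying C2–O as a silyl ether through the oxidation keeps the three oxygens distinct until the end; a free resorcinol would leave two hydroxyls to compete. The forward reaction is a buffered fluoride cleavage of a vinylogous silyl ester.

**14 to 13.** Removing the C1 carbonyl oxygen takes quinone 14 back to phenol 13, in which C4 carries the free hydroxyl, C2 the silyl ether and C5 the methyl ether. Building the ring directly at the quinone or hydroquinone level would ask the ring-forming step to deliver four oxygens. Here the forward reaction only has to oxidise a phenol at its para position, and both ortho positions (C3 and C5) are blocked.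

**13 to 8 and 5.** Cutting C3–C4, C1–C2 and C4–C5 splits the ring into the two-carbon siloxyalkyne 5 (C2, C3) and the four-carbon diazo enone 8 (C4, C5, C6, C1). Diazo enone 8 is the latent form of vinylketene 9, and the forward process runs through cyclobutenone 10, dienylketene 11 and dienone 12. The neighbouring cut, between C3 and the chain, would need metalation of a trioxygenated arene and alkylation with a C20 halide, and would leave the oxygens undifferentiated. The chosen cut gives two acyclic fragments and sets the substitution pattern in the bond-forming events. The forward reaction must take one orientation in the [2+2] step.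

**5 to 2 and 1.** The siloxyalkyne is cut at its O–Si bond and at the C2–C3 bond, leading through ynolate 4 and dibromo enolate 3 to ethyl henicosanoate 2, the ester of commercial acid 1. The carboxyl carbon becomes C2 and the carbon of dibromomethane becomes C3, which receives the migrating icosyl group. Oxidising a C22 terminal alkyne instead would first require building that alkyne. The forward reaction needs a clean carbenoid rearrangement and silylation on oxygen.

**8 to 7 and 6.** The diazo carbon of 8 is the methyl carbon of commercial (E)-4-methoxybut-3-en-2-one 6. The C=N bond is cut back to the trifluoroacetyl-activated diketone 7, because simple ketone enolates do not accept a diazo group efficiently and the acyl chloride plus diazomethane route is less convenient. The forward reactions are a kinetic enolate acylation and a diazo transfer with loss of the activating group.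

## Roads not taken

**Alternative 1:** Michael–Dieckmann annulation of a tetronate. The cut is at C1–C6 and C4–C5. The anion at the OCH2 carbon of 4-(benzyloxy)-3-icosylfuran-2(5H)-one A2 would add to the CH2 of 1-methoxyvinyl phenyl sulfone A3. The sulfonyl carbanion would then attack the lactone carbonyl, and loss of the sulfonyl group as sulfinate would aromatise the ring to 2-(benzyloxy)-3-icosyl-5-methoxybenzene-1,4-diol A1.

- Merits: A1 has all four oxygens in place and differentiated at the hydroquinone level, so no oxygen has to be introduced afterwards and the final oxidation is trivial. The chemistry is ionic and needs no lamp. In oxidation-level economy this road is better than the chosen plan.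
- Weak points: the acceptor A3 is deactivated by its α-methoxy group, and the carbanion it produces is destabilised by the adjacent oxygen. That carbanion must attack a vinylogous carbonate carbonyl through a strained oxygen-bridged intermediate. The tetronate dienolate is ambident. Annulations of this type are established for phthalide donors that carry their own leaving group, not for this donor–acceptor pairing. A2 needs several steps, because C-alkylation of a tetronic acid with a C20 halide competes with O-alkylation. Hydrogenolysis of the benzyl ether at the end would reduce the quinone and require reoxidation.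
- Comparison: the chosen plan must add one oxygen after ring formation, but its ring-forming step belongs to an established reaction class and the site of that oxidation is unambiguous.

**Alternative 2:** Oxalate condensation with a 2,3-diketone. The cut is at C3–C4 and C5–C6. Both α-carbons of tetracosane-2,3-dione A5, derived from docosanoic acid A7, would condense with the two ester carbons of diethyl oxalate A6 under a hindered alkoxide base, giving 2,5-dihydroxy-3-icosyl-1,4-benzoquinone A4 at the correct oxidation level.

- Merits: this is the shortest road. It uses a cheap fatty acid, no protecting groups and no photochemistry, and it scales easily. If it worked as drawn it would beat the chosen plan in step count.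
- Weak points: a 1,2-diketone enolisable on both sides is prone to self-aldol condensation under the base needed for the double Claisen reaction. More seriously, A4 must then be methylated on the C5 hydroxyl and not on the C2 hydroxyl. The two vinylogous acids differ only in their neighbour (H against icosyl). Steric bias should favour C5 but is unlikely to be exclusive, so the 2-methoxy isomer and the dimethyl ether would have to be removed from a waxy mixture.
- Comparison: against the shorter sequence, the chosen plan sets the fact that the three oxygens are already differentiated when the ring closes, so the regiochemistry rests on bond construction and not on a late selectivity.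

**Alternative 3:** Ring expansion of a squarate-derived cyclobutenone. The cut is at C1–C6. Heating 2-tert-butoxy-4-hydroxy-3-icosyl-4-(1-methoxyvinyl)cyclobut-2-en-1-one A9 would open the four-membered ring to a dienylketene, whose ketene carbon bonds to the vinyl CH2 to give 2-tert-butoxy-3-icosyl-5-methoxybenzene-1,4-diol A8.

- Merits: the rearrangement is thermal and well studied, both quinone oxygens are present from the start, and the tert-butyl ether leaves with acid. In oxidation economy it equals alternative 1 and is better than the chosen plan.
- Weak points: A9 is the regioisomer that the usual order of additions does not give. An organolithium adds to 3-tert-butoxy-4-icosylcyclobut-3-ene-1,2-dione A10 at the carbonyl next to the alkoxy-bearing carbon, because the other carbonyl is a vinylogous ester. That places the carbinol beside the tert-butoxy carbon and leads to 2-hydroxy-3-icosyl-6-methoxy-1,4-benzoquinone A11, not to 15. Reversing the regiochemistry needs extra steps (methoxyvinyl addition first, carbinol protection, alkyl addition, acid-induced transposition), and the 1-methoxyvinyl enol ether and the tert-butyl ether are unlikely to survive the acid.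
- Comparison: step counts are similar; the chosen plan fixes the regiochemistry through the polarisation of the ynol ether and carries no acid-labile enol ether past ring formation.

Key step: step 5

Remark on the chemistry: diketone 7 is drawn in its diketo form although it should exist largely as the chelated enol; cyclobutenone 10 and dienone 12 are racemic transients whose sp3 centres disappear on the way to 13.

## Route

Step 1
Reactants: 1 henicosanoic acid
Product: 2 ethyl henicosanoate
Conditions: EtOH, H2SO4 (cat.), reflux
Reagents that add atoms: ethanol, CCO
Why: Fischer esterification of an unhindered fatty acid in excess ethanol; the ethyl ester is the substrate class on which the ester-to-ynolate homologation is established.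

Step 2
Reactants: 2 ethyl henicosanoate
Product: 5 1-(triisopropylsiloxy)docos-1-yne, via lithium 1,1-dibromodocos-1-en-2-olate 3 (not isolated), via lithium docos-1-yn-1-olate 4 (not isolated)
Conditions: lithium 2,2,6,6-tetramethylpiperidide, CH2Br2, THF, −78 °C; add 2; n-BuLi, −78 °C to rt; i-Pr3SiCl, −78 °C to rt
Reagents that add atoms: dibromomethane, BrCBr; chlorotriisopropylsilane, CC(C)[Si](Cl)(C(C)C)C(C)C
Why: Kowalski ester homologation halted at the ynolate: LiCHBr2 adds to the ester, the dibromo ketone is deprotonated to enolate 3, bromine–lithium exchange with n-BuLi gives a carbenoid whose icosyl group shifts to the neighbouring carbon on warming, and ynolate 4 results. The hindered chlorosilane traps 4 on oxygen and not on carbon, and the triisopropylsilyl ynol ether is robust enough for rapid chromatography.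

Step 3
Reactants: 6 (E)-4-methoxybut-3-en-2-one
Product: 7 (E)-1,1,1-trifluoro-6-methoxyhex-5-ene-2,4-dione
Conditions: LiN(SiMe3)2, THF, −78 °C; CF3CO2CH2CF3, −78 °C; cold dilute HCl work-up, crude used at once
Reagents that add atoms: 2,2,2-trifluoroethyl trifluoroacetate, O=C(OCC(F)(F)F)C(F)(F)F
Why: The methyl group is the only enolisable position of 6, so LiN(SiMe3)2 gives a single enolate, which undergoes Claisen-type C-acylation with the activated trifluoroacetate; the trifluoroacetyl group turns the methyl carbon into an acidic 1,3-dicarbonyl methylene ready for diazo transfer.

Step 4
Reactants: 7 (E)-1,1,1-trifluoro-6-methoxyhex-5-ene-2,4-dione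
Product: 8 (E)-1-diazo-4-methoxybut-3-en-2-one
Conditions: MeSO2N3, Et3N, H2O (1 equiv), MeCN, rt
Reagents that add atoms: methanesulfonyl azide, CS(=O)(=O)N=[N+]=[N-]
Why: Detrifluoroacetylative (Regitz-type) diazo transfer: the triethylammonium enolate of 7 attacks the terminal nitrogen of the sulfonyl azide and the adduct fragments with the trifluoroacetyl group leaving on the sulfonamide nitrogen, so the diazo group ends up on the former methyl carbon of 6 under conditions mild enough for the enol ether.

Step 5
Reactants: 8 (E)-1-diazo-4-methoxybut-3-en-2-one; 5 1-(triisopropylsiloxy)docos-1-yne
Product: 13 2-icosyl-6-methoxy-3-(triisopropylsiloxy)phenol, via vinylketene 9 (not isolated), via 4-vinylcyclobutenone 10 (not isolated), via dienylketene 11 (not isolated), via cyclohexa-2,4-dienone 12 (not isolated)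
Conditions: hν (254 nm, low-pressure Hg lamps, Vycor), ClCH2CH2Cl, rt; then 80 °C
Reagents that add atoms: none
Why: Light expels N2 from 8 and the (E)-2-methoxyvinyl group migrates with retention of its geometry (Wolff rearrangement) to give vinylketene 9. The polarised ynol ether 5 then adds across the ketene C=C in a [2+2] cycloaddition, its nucleophilic icosyl-bearing carbon bonding to the ketene carbonyl carbon (C3–C4) and its oxygenated carbon to the ketene α-carbon (C1–C2), which gives the 4-vinylcyclobutenone 10. Reversible four-electron conrotatory opening of 10, thermal at 80 °C or photochemical during the irradiation, gives dienylketene 11, and only the isomer with the methoxyvinyl group turned inward can react further. The benzene ring is closed by six-electron disrotatory electrocyclisation of 11, the ketene carbon bonding to the methoxy-bearing terminus (C4–C5), and the cyclohexa-2,4-dienone 12 tautomerises irreversibly to phenol 13. The closest known reaction type is the Danheiser benzannulation in its photochemical Wolff variant, which is established for α-diazo enones and triisopropylsiloxyalkynes. No stereocentre survives, since the sp3 ring carbons of 10 and 12 are transient and the alkene geometry of 8 is lost on aromatisation. The one selectivity needed is the orientation of the [2+2] step, and it is secured by the oxygen lone pair of 5, which makes the alkyl-bearing carbon the nucleophile and the ketene carbonyl carbon its electrophilic partner, so the icosyl group ends up between the two oxygenated carbons.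

Step 6
Reactants: 13 2-icosyl-6-methoxy-3-(triisopropylsiloxy)phenol
Product: 14 3-icosyl-5-methoxy-2-(triisopropylsiloxy)-1,4-benzoquinone
Conditions: (KSO3)2NO, KH2PO4, methyltrioctylammonium chloride (cat.), CH2Cl2/H2O, rt
Reagents that add atoms: potassium nitrosodisulfonate, [O]N(S(=O)(=O)[O-])S(=O)(=O)[O-].[K+].[K+]
Why: Teuber oxidation with Fremy's salt: the nitroxyl radical abstracts the phenolic hydrogen, a second equivalent couples with the phenoxyl radical at the para carbon and the adduct collapses to the 1,4-quinone. Both ortho positions of the free hydroxyl are substituted and the other ring oxygens are capped, so the new carbonyl can form only at C1; the phase-transfer salt brings the oxidant to the lipophilic substrate.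

Step 7
Reactants: 14 3-icosyl-5-methoxy-2-(triisopropylsiloxy)-1,4-benzoquinone
Product: 15 irisoquin D (2-hydroxy-3-icosyl-5-methoxy-1,4-benzoquinone)
Conditions: Bu4NF, AcOH, THF, 0 °C; dilute HCl work-up
Reagents that add atoms: none
Why: Fluoride-mediated cleavage of the Si–O bond of a 2-siloxyquinone, a vinylogous silyl ester that is far more labile than an aryl silyl ether; acetic acid buffers the medium so that the methoxy group is not displaced and the quinone is not degraded by basic fluoride, and acidic work-up returns the hydroxyquinone in its neutral form.

## Compound list

1 | henicosanoic acid | CCCCCCCCCCCCCCCCCCCCC(=O)O | starting material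
2 | ethyl henicosanoate | CCCCCCCCCCCCCCCCCCCCC(=O)OCC | intermediate
3 | lithium 1,1-dibromodocos-1-en-2-olate | CCCCCCCCCCCCCCCCCCCCC([O-])=C(Br)Br.[Li+] | intermediate
4 | lithium docos-1-yn-1-olate | CCCCCCCCCCCCCCCCCCCCC#C[O-].[Li+] | intermediate
5 | 1-(triisopropylsiloxy)docos-1-yne | CCCCCCCCCCCCCCCCCCCCC#CO[Si](C(C)C)(C(C)C)C(C)C | intermediate
6 | (E)-4-methoxybut-3-en-2-one | CO/C=C/C(C)=O | starting material
7 | (E)-1,1,1-trifluoro-6-methoxyhex-5-ene-2,4-dione | CO/C=C/C(=O)CC(=O)C(F)(F)F | intermediate
8 | (E)-1-diazo-4-methoxybut-3-en-2-one | CO/C=C/C(=O)C=[N+]=[N-] | intermediate
9 | (E)-4-methoxybuta-1,3-dien-1-one (vinylketene) | CO/C=C/C=C=O | intermediate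
10 | 2-icosyl-4-[(E)-2-methoxyvinyl]-3-(triisopropylsiloxy)cyclobut-2-en-1-one (racemic) | CCCCCCCCCCCCCCCCCCCCC1=C(O[Si](C(C)C)(C(C)C)C(C)C)C(/C=C/OC)C1=O | intermediate
11 | (3E,5E)-2-icosyl-6-methoxy-3-(triisopropylsiloxy)hexa-1,3,5-trien-1-one (dienylketene) | CCCCCCCCCCCCCCCCCCCCC(=C=O)/C(O[Si](C(C)C)(C(C)C)C(C)C)=C\C=C\OC | intermediate
12 | 2-icosyl-6-methoxy-3-(triisopropylsiloxy)cyclohexa-2,4-dien-1-one (racemic) | CCCCCCCCCCCCCCCCCCCCC1=C(O[Si](C(C)C)(C(C)C)C(C)C)C=CC(OC)C1=O | intermediate
13 | 2-icosyl-6-methoxy-3-(triisopropylsiloxy)phenol | CCCCCCCCCCCCCCCCCCCCc1c(O)c(OC)ccc1O[Si](C(C)C)(C(C)C)C(C)C | intermediate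
14 | 3-icosyl-5-methoxy-2-(triisopropylsiloxy)-1,4-benzoquinone | CCCCCCCCCCCCCCCCCCCCC1=C(O[Si](C(C)C)(C(C)C)C(C)C)C(=O)C=C(OC)C1=O | intermediate
15 | irisoquin D, 2-hydroxy-3-icosyl-5-methoxy-1,4-benzoquinone | CCCCCCCCCCCCCCCCCCCCC1=C(O)C(=O)C=C(OC)C1=O | target

## Step count and risk assessment

Total step count: 7. Longest linear sequence: 5 steps (1 to 2 to 5 to 13 to 14 to 15; the branch from 6 through 7 and 8 is equally long).

**Step 5 (key step).** Several processes can erode this step:
- the ketocarbene from the vinylogous-ester diazo ketone may be diverted before it rearranges, for example after E-to-Z photoisomerisation of the enone;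
- the phenol formed absorbs at the irradiation wavelength and slows late conversion;
- the phenol can be O-acylated by ketene that is still being generated;
- the thermal passage from cyclobutenone 10 to 13 may stall, because the methoxyvinyl group prefers to rotate outward on ring opening.

Fallback, from 5, rejoining the route at 13: the same ketene would be generated in the dark. Commercial (E)-4-methoxybut-2-enoic acid F1 is converted with oxalyl chloride and catalytic DMF into (E)-4-methoxybut-2-enoyl chloride F2. Slow addition of F2 to siloxyalkyne 5 and Et3N in toluene causes 1,4-dehydrochlorination to vinylketene 9, which 5 intercepts in the [2+2] cycloaddition to give 10. Heating the filtered solution to 80–110 °C then carries 10 through 11 and 12 to 13. Dehydrohalogenation of α,β-unsaturated acid chlorides is a known source of vinylketenes for [2+2] cycloadditions, and ynol silyl ethers are among the most reactive ketenophiles. Any 13 acylated by surplus F2 would be released by brief K2CO3/MeOH treatment at 0 °C.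

**Step 2.** The C21 ester may come out of solution at −78 °C, so that addition of LiCHBr2 and the later exchange are incomplete. Protonation of the ynolate before silylation, silylation on carbon, and hydrolysis of the ynol ether on acidic silica are further possible losses.

Fallback, from ester 2, rejoining at 5 through ynolate 4: 2 is reduced with i-Bu2AlH at −78 °C to henicosanal F3. Corey–Fuchs olefination (CBr4, PPh3) gives 1,1-dibromodocos-1-ene F4, and n-BuLi followed by water gives docos-1-yne F5. Deprotonation with LiN(SiMe3)2 gives lithium docos-1-yn-1-ide F6, which is oxidised in the same flask by lithium tert-butyl peroxide (from t-BuOOH and LiN(SiMe3)2) to ynolate 4. Silylation with i-Pr3SiOSO2CF3 gives 5.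

**Step 3.** During the acidic work-up or on standing, the enol oxygen of the trifluoroacetyl diketone can add to the methoxyvinyl terminus with loss of methanol, closing a six-membered oxygen heterocycle. Retro-Claisen loss of the trifluoroacetyl group is a second risk.

Fallback, from enone 6, rejoining at 8 and replacing steps 3 and 4: the 1,3-dicarbonyl is kept as its salt and never protonated. Enone 6 is formylated with ethyl formate and NaOEt in Et2O, and sodium (1Z,4E)-5-methoxy-3-oxopenta-1,4-dien-1-olate F7 is collected as the precipitated salt. Treating F7 with p-toluenesulfonyl azide in EtOH/CH2Cl2 brings about deformylative (Regitz) diazo transfer and gives 8 directly.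

**Step 6.** Electron transfer across the phase boundary may be slow for the waxy substrate. The phenoxyl radical may dimerise or couple at the methoxy-bearing ortho carbon with loss of methanol. The silyl ether may partly hydrolyse in the aqueous buffer and give mixtures.

Fallback, from 13, rejoining at 15 and replacing steps 6 and 7: the order of the last two operations is reversed and the oxidant class is changed. Phenol 13 is desilylated with Bu4NF in THF to 2-icosyl-4-methoxybenzene-1,3-diol F8. F8 is oxidised with O2 under catalysis by Co(salen), the divalent cobalt complex N,N'-bis(salicylidene)ethylenediaminatocobalt, in DMF/THF. Oxidation para to the C4 hydroxyl and oxidation ortho to the C2 hydroxyl give tautomers of the same product, 15.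

## Further compounds

F1 | step 5 | (E)-4-methoxybut-2-enoic acid | COC/C=C/C(=O)O
F2 | step 5 | (E)-4-methoxybut-2-enoyl chloride | COC/C=C/C(=O)Cl
F3 | step 2 | henicosanal | CCCCCCCCCCCCCCCCCCCCC=O
F4 | step 2 | 1,1-dibromodocos-1-ene | CCCCCCCCCCCCCCCCCCCCC=C(Br)Br
F5 | step 2 | docos-1-yne | CCCCCCCCCCCCCCCCCCCCC#C
F6 | step 2 | lithium docos-1-yn-1-ide | CCCCCCCCCCCCCCCCCCCCC#[C-].[Li+]
F7 | step 3 | sodium (1Z,4E)-5-methoxy-3-oxopenta-1,4-dien-1-olate | CO/C=C/C(=O)/C=C\[O-].[Na+]
F8 | step 6 | 2-icosyl-4-methoxybenzene-1,3-diol | CCCCCCCCCCCCCCCCCCCCc1c(O)c(OC)ccc1O
A1 | alternative 1 | 2-(benzyloxy)-3-icosyl-5-methoxybenzene-1,4-diol | CCCCCCCCCCCCCCCCCCCCc1c(O)c(OC)cc(O)c1OCc1ccccc1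
A2 | alternative 1 | 4-(benzyloxy)-3-icosylfuran-2(5H)-one | CCCCCCCCCCCCCCCCCCCCC1=C(OCc2ccccc2)COC1=O
A3 | alternative 1 | 1-methoxyvinyl phenyl sulfone | C=C(OC)S(=O)(=O)c1ccccc1
A4 | alternative 2 | 2,5-dihydroxy-3-icosyl-1,4-benzoquinone | CCCCCCCCCCCCCCCCCCCCC1=C(O)C(=O)C=C(O)C1=O
A5 | alternative 2 | tetracosane-2,3-dione | CCCCCCCCCCCCCCCCCCCCCC(=O)C(C)=O
A6 | alternative 2 | diethyl oxalate | CCOC(=O)C(=O)OCC
A7 | alternative 2 | docosanoic acid | CCCCCCCCCCCCCCCCCCCCCC(=O)O
A8 | alternative 3 | 2-tert-butoxy-3-icosyl-5-methoxybenzene-1,4-diol | CCCCCCCCCCCCCCCCCCCCc1c(O)c(OC)cc(O)c1OC(C)(C)C
A9 | alternative 3 | 2-tert-butoxy-4-hydroxy-3-icosyl-4-(1-methoxyvinyl)cyclobut-2-en-1-one (racemic) | CCCCCCCCCCCCCCCCCCCCC1=C(OC(C)(C)C)C(=O)C1(O)C(=C)OC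
A10 | alternative 3 | 3-tert-butoxy-4-icosylcyclobut-3-ene-1,2-dione | CCCCCCCCCCCCCCCCCCCCC1=C(OC(C)(C)C)C(=O)C1=O
A11 | alternative 3 | 2-hydroxy-3-icosyl-6-methoxy-1,4-benzoquinone | CCCCCCCCCCCCCCCCCCCCC1=C(O)C(=O)C(OC)=CC1=O
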